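**Plan**

1. Numbering used below (bicyclo[3.2.1]octene core): C1 = quaternary bridgehead bound to the arene; C2=C3(CH3) = ring alkene; C4 = CH2; C5 = benzylic CH bridgehead; C6/C7 = the two arene carbons; C8 = one-carbon bridge carrying the prenyl group; ring A = the ene-dione ring fused across C1–C8.
2. Retrosynthesis: the phenols go back to methyl ethers (via the quinone); ring A is cut at CH=CH (ring-closing metathesis) and at both C(O)–CH bonds (vinyl additions) back to a C1,C8-diester; one retro-[4+2] then cuts C4–C5 and C1–C8, which opens the five-, six- and seven-membered rings of the bridged core together.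
3. Enabling feature: the cyclohexene C1–C2=C3(CH3)–C4–C5–C8 is a Diels–Alder retron whose diene terminus C1 and dienophile carbon C5 sit on adjacent carbons (C7, C6) of the hydroquinone ring, so the arene is a built-in two-atom tether that allows only the bridged mode.
4. Forward: 2-bromo-3,6-dimethoxybenzaldehyde → Z-enoate arm (dienophile) → arylacetate → 2-aryl dienoate arm (diene) → intramolecular [4+2] (whole bridged core, both quaternary centres) → diol, dialdehyde, two staged vinyl additions through a lactol, metathesis and oxidation (ring A) → oxidative demethylation and reduction.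
5. Stereochemistry: all three stereocentres arise in the cycloaddition. C1/C5 are cis by the arene bridge, C8 follows from the Z geometry of the enoate, and the absolute sense comes from a menthyl ester auxiliary (diastereomer separation) that is cleaved in the next reduction.

Key step: step 9

Assumption: one enantiomer of the menthyl ester is taken to favour, or at least to allow isolation of, the cycloadduct of target configuration; the sense of the bias is not assigned in advance.

Step 1
Reactants: 1 2-bromo-1,4-dimethoxybenzene
Product: 2 2-bromo-3,6-dimethoxybenzaldehyde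
Conditions: LiN(iPr)2, THF, −78 °C; then DMF, −78 °C to rt
Reagents that add atoms: N,N-dimethylformamide, CN(C)C=O
Why: Directed ortho-lithiation removes the ring proton flanked by Br and OMe (the most acidic one) and the aryllithium is formylated by DMF; no stereocentre is formed.

Step 2
Reactants: 3 menthol (enantiomer giving the (1R,5R,8S) cycloadduct in step 9); 4 bromoacetyl bromide
Product: 5 menthyl bromoacetate
Conditions: Et3N, CH2Cl2, 0 °C to rt
Reagents that add atoms: none
Why: Nucleophilic acyl substitution of the acid bromide by the secondary alcohol installs the chiral ester, the three menthyl stereocentres being untouched.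

Step 3
Reactants: 5 menthyl bromoacetate; 6 diphenyl phosphite
Product: 7 menthyl 2-(diphenoxyphosphoryl)acetate
Conditions: Et3N, CH2Cl2, 0 °C to rt
Reagents that add atoms: none
Why: Michaelis–Becker alkylation of the diphenyl phosphite anion by the α-bromo ester gives the diaryl phosphonoacetate needed for a Z-selective olefination; no stereocentre is formed.

Step 4
Reactants: 7 menthyl 2-(diphenoxyphosphoryl)acetate; 8 1-bromo-3-methylbut-2-ene
Product: 9 menthyl 2-(diphenoxyphosphoryl)-5-methylhex-4-enoate (both C2 epimers)
Conditions: NaH, DMSO, rt
Reagents that add atoms: none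
Why: SN2 C-alkylation of the stabilised phosphonoacetate anion by the primary allylic bromide; the new α-stereocentre is destroyed in step 5, so the epimer mixture is used.

Step 5
Reactants: 2 2-bromo-3,6-dimethoxybenzaldehyde; 9 menthyl 2-(diphenoxyphosphoryl)-5-methylhex-4-enoate
Product: 10 menthyl (2Z)-2-[(2-bromo-3,6-dimethoxyphenyl)methylidene]-5-methylhex-4-enoate
Conditions: NaH, THF, −78 °C to 0 °C; chromatographic removal of the E isomer
Reagents that add atoms: none
Why: Horner–Wadsworth–Emmons olefination with a diaryl phosphonate, whose fast irreversible elimination from the syn adduct should give the Z trisubstituted enoate (aryl cis to the ester), the geometry that later fixes C8.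

Step 6
Reactants: 10 the Z-enoate aryl bromide; 11 (2-ethoxy-2-oxoethyl)zinc bromide
Product: 12 menthyl (2Z)-2-{[2-(2-ethoxy-2-oxoethyl)-3,6-dimethoxyphenyl]methylidene}-5-methylhex-4-enoate
Conditions: Pd2(dba)3 (2.5 mol %), XPhos (10 mol %), THF, 60 °C
Reagents that add atoms: none
Why: Palladium-catalysed Negishi-type α-arylation of an ester with a Reformatsky reagent, whose low basicity tolerates the enoate; no stereocentre is formed.

Step 7
Reactants: 12 the arylacetate; 13 methacrolein
Product: 14 aldol adduct, in which the arylacetate carbon of 12 carries a 1-hydroxy-2-methylprop-2-enyl group (diastereomer mixture)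
Conditions: LiN(SiMe3)2, THF, −78 °C; then 13, −78 °C
Reagents that add atoms: none
Why: Aldol 1,2-addition of the lithium enolate of the arylacetate (the most acidic CH2) to the enal at low temperature; both new stereocentres disappear in step 8.

Step 8
Reactants: 14 the aldol adduct
Product: 16 menthyl (2Z)-2-({2-[(2E)-1-ethoxy-4-methyl-1-oxopenta-2,4-dien-2-yl]-3,6-dimethoxyphenyl}methylidene)-5-methylhex-4-enoate, via allylic mesylate 15 (not isolated)
Conditions: MsCl, Et3N, CH2Cl2, 0 °C; then DBU, rt
Reagents that add atoms: none
Why: Mesylation and E1cB elimination through the ester enolate should give the conjugated dienoate as the E isomer, with the ester trans and the twisted aryl ring cis to the isopropenyl group, which is the arrangement the cycloaddition needs.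

Step 9
Reactants: 16 the 2-aryl dienoate / Z-enoate
Product: 17 cycloadduct: 6,7-(dimethoxybenzo)bicyclo[3.2.1]oct-2-ene with CO2Et on C1, CH3 on C3, and prenyl and CO2-menthyl on C8 (ester syn to the benzo ring); (1R,5R,8S)
Conditions: PhMe (0.01 M), BHT (cat.), sealed tube, 130 °C; separation of the diastereomers
Reagents that add atoms: none
Why: Proposed new method: heating should bring about a concerted but asynchronous thermal [4+2] cycloaddition in which the s-cis diene C1=C2–C3(CH3)=C4H2 of the 2-aryl dienoate adds suprafacially across the Z-enoate C5=C8 on the neighbouring arene carbon, the C4–C5 bond leading and the C1–C8 bond between the two fully substituted carbons following, each developing centre being stabilised by its ester. The closest known reaction types are the type 1 intramolecular Diels–Alder reaction and, for this very bond pattern, the photochemical intramolecular [4+2] closure of 1-(2-vinylphenyl)buta-1,3-dienes to benzobicyclo[3.2.1]octadienes; what is new is the thermal, stereospecific version on fully substituted termini. Since the tether is only C6–C7, fused closure is impossible and the bridged mode results: the five-membered ring C1–C8–C5–C6–C7 closes by the C1–C8 bond (distal dienophile carbon to tethered diene terminus), and the cyclohexene C1–C2=C3–C4–C5–C8, with it the seven-membered ring through the arene, closes by the C4–C5 bond. C1 and C5 are forced cis by the arene bridge, C8 is set by the Z geometry (the ester cis to the aryl group ends syn to the benzo ring, the prenyl group over the C2=C3 bridge), and the absolute sense comes from the menthyl ester, which makes the two helical transition states diastereomeric, the wanted adduct being separated from the other. The step needs periselectivity over ene, [2+2] and E/Z-isomerisation paths and over intermolecular reaction; the flanking ortho groups that twist both π-systems out of the arene plane and face to face, the aryl group in the inside position of the diene (which places C4 next to C5), high dilution and the moderate temperature should secure it.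

Step 10
Reactants: 17 the cycloadduct
Product: 18 diol: 1,8-bis(hydroxymethyl) analogue of 17 (ring stereocentres unchanged)
Conditions: LiAlH4, THF, 0 °C to reflux
Reagents that add atoms: none
Why: Hydride reduction of both hindered esters to primary alcohols, which also releases the auxiliary; no stereocentre carries an enolisable hydrogen, so none is affected.

Step 11
Reactants: 18 the diol
Product: 19 dialdehyde: 1,8-diformyl analogue of 17
Conditions: (COCl)2, DMSO, CH2Cl2, −78 °C; then Et3N, −78 °C to 0 °C
Reagents that add atoms: none
Why: Swern oxidation, in which both hydroxyls are activated before the base is added, so lactol and lactone formation from the 1,4-diol is avoided; the aldehydes sit on quaternary carbons and cannot epimerise.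

Step 12
Reactants: 19 the dialdehyde; 20 vinylmagnesium bromide
Product: 21 lactol mono-adduct: the C1 formyl group has become a CH(CH=CH2)–O unit whose oxygen is closed onto the C8 formyl carbon as a five-membered cyclic hemiacetal fused across C1–C8 (epimers at both new carbons)
Conditions: 20 (1.05 equiv), THF, −78 °C; aq. NH4Cl quench at −78 °C
Reagents that add atoms: none
Why: Grignard 1,2-addition to a non-enolisable aldehyde, expected first at the outward-pointing bridgehead (C1) formyl group, after which the magnesium alkoxide closes onto the neighbouring formyl group to a five-membered lactolate that resists further attack at −78 °C (the known behaviour of 1,4-dialdehydes towards one equivalent of a Grignard reagent), so only one vinyl group is introduced; the configurations of the two new centres are immaterial because both carbons end as ketones in step 15, and which aldehyde reacts first has no bearing on the outcome of step 13.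

Step 13
Reactants: 21 the lactol; 20 vinylmagnesium bromide
Product: 22 bis(vinyl carbinol): 1,8-bis(1-hydroxyprop-2-en-1-yl) analogue of 17 (carbinol epimers)
Conditions: 20 (4 equiv), THF, 0 °C to rt
Reagents that add atoms: none
Why: Excess Grignard reagent deprotonates the lactol and adds 1,2 to the ring-opened alkoxy aldehyde that is in equilibrium with the lactolate at the higher temperature (the standard conversion of a lactol into a diol); the configuration of the new carbinol carbon does not matter because it is oxidised in step 15.

Step 14
Reactants: 22 the bis(vinyl carbinol)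
Product: 23 tetracyclic diol: ring A closed as a cyclohex-2-ene-1,4-diol across C1–C8 (carbinol epimers), arene as dimethyl ether
Conditions: RuCl2(PCy3)2(=CHPh) (first-generation Grubbs catalyst, 10 mol %), CH2Cl2, 40 °C
Reagents that add atoms: none
Why: Ring-closing metathesis of the two terminal vinyl groups forms ring A, the less active first-generation catalyst being chosen so that the trisubstituted prenyl and ring alkenes stay out of the reaction.

Step 15
Reactants: 23 the tetracyclic diol
Product: 24 O,O′-dimethyl ether of the target (ring A ene-dione)
Conditions: Dess–Martin periodinane, CH2Cl2, rt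
Reagents that add atoms: none
Why: Dess–Martin oxidation of both allylic alcohols gives the ene-dione, which can neither enolise towards nor aromatise across the two quaternary ring-fusion carbons.

Step 16
Reactants: 24 the dimethyl ether
Product: 26 the target hydroquinone (1R,5R,8S in the numbering above), via quinone 25 (not isolated)
Conditions: (NH4)2Ce(NO3)6, MeCN/H2O, 0 °C; then aq. Na2S2O4, EtOAc, rt (short contact)
Reagents that add atoms: water, O
Why: Oxidative demethylation by tetravalent cerium gives the p-quinone (oxygen from water), which dithionite should reduce far faster than the ene-dione, so the hydroquinone is released without touching ring A or the stereocentres.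

**Compound list**

1 | 2-bromo-1,4-dimethoxybenzene | COc1ccc(OC)c(Br)c1 | starting material
2 | 2-bromo-3,6-dimethoxybenzaldehyde | COc1ccc(OC)c(C=O)c1Br | intermediate
3 | menthol (single enantiomer; its stereocentres are left unspecified in the SMILES here and in the menthyl esters) | OC1CC(C)CCC1C(C)C | starting material
4 | bromoacetyl bromide | BrCC(Br)=O | starting material
5 | menthyl bromoacetate | BrCC(=O)OC1CC(C)CCC1C(C)C | intermediate
6 | diphenyl phosphite | O=[PH](Oc1ccccc1)Oc1ccccc1 | starting material
7 | menthyl 2-(diphenoxyphosphoryl)acetate | O=C(CP(=O)(Oc1ccccc1)Oc1ccccc1)OC1CC(C)CCC1C(C)C | intermediate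
8 | 1-bromo-3-methylbut-2-ene (prenyl bromide) | CC(C)=CCBr | starting material
9 | menthyl 2-(diphenoxyphosphoryl)-5-methylhex-4-enoate (both C2 epimers) | CC(C)=CCC(C(=O)OC1CC(C)CCC1C(C)C)P(=O)(Oc1ccccc1)Oc1ccccc1 | intermediate
10 | menthyl (2Z)-2-[(2-bromo-3,6-dimethoxyphenyl)methylidene]-5-methylhex-4-enoate | CC(C)=CC/C(C(=O)OC1CC(C)CCC1C(C)C)=C/c1c(OC)ccc(OC)c1Br | intermediate
11 | (2-ethoxy-2-oxoethyl)zinc bromide | CCOC(=O)C[Zn]Br | starting material
12 | menthyl (2Z)-2-{[2-(2-ethoxy-2-oxoethyl)-3,6-dimethoxyphenyl]methylidene}-5-methylhex-4-enoate | CC(C)=CC/C(C(=O)OC1CC(C)CCC1C(C)C)=C/c1c(OC)ccc(OC)c1CC(=O)OCC | intermediate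
13 | methacrolein (2-methylprop-2-enal) | CC(=C)C=O | starting material
14 | aldol adduct: 12 with a 1-hydroxy-2-methylprop-2-enyl group on the arylacetate carbon (diastereomer mixture) | CC(C)=CC/C(C(=O)OC1CC(C)CCC1C(C)C)=C/c1c(OC)ccc(OC)c1C(C(=O)OCC)C(O)C(C)=C | intermediate
15 | methanesulfonate of 14 | CC(C)=CC/C(C(=O)OC1CC(C)CCC1C(C)C)=C/c1c(OC)ccc(OC)c1C(C(=O)OCC)C(OS(C)(=O)=O)C(C)=C | intermediate
16 | menthyl (2Z)-2-({2-[(2E)-1-ethoxy-4-methyl-1-oxopenta-2,4-dien-2-yl]-3,6-dimethoxyphenyl}methylidene)-5-methylhex-4-enoate | CC(C)=CC/C(C(=O)OC1CC(C)CCC1C(C)C)=C/c1c(OC)ccc(OC)c1/C(C(=O)OCC)=C\C(C)=C | intermediate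
17 | cycloadduct, (1R,5R,8S): 6,7-(dimethoxybenzo)bicyclo[3.2.1]oct-2-ene, 1-CO2Et, 3-CH3, 8-prenyl, 8-CO2-menthyl syn to the benzo ring | CC(C)=CC[C@]1(C(=O)OC3CC(C)CCC3C(C)C)[C@@H]2CC(C)=C[C@@]1(C(=O)OCC)c1c(OC)ccc(OC)c12 | intermediate
18 | diol: 1,8-bis(hydroxymethyl) analogue of 17, ring configuration unchanged | CC(C)=CC[C@]1(CO)[C@@H]2CC(C)=C[C@@]1(CO)c1c(OC)ccc(OC)c12 | intermediate
19 | dialdehyde: 1,8-diformyl analogue of 17, ring configuration unchanged | CC(C)=CC[C@]1(C=O)[C@@H]2CC(C)=C[C@@]1(C=O)c1c(OC)ccc(OC)c12 | intermediate
20 | vinylmagnesium bromide | C=C[Mg]Br | starting material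
21 | lactol mono-adduct: C1 carries CH(CH=CH2)–O, closed onto the C8 formyl carbon as a five-membered cyclic hemiacetal fused across C1–C8 (epimers at both new carbons), ring configuration unchanged | CC(C)=CC[C@]1(C(O)OC3C=C)[C@@H]2CC(C)=C[C@@]13c1c(OC)ccc(OC)c12 | intermediate
22 | bis(vinyl carbinol): 1,8-bis(1-hydroxyprop-2-en-1-yl) analogue of 17 (carbinol epimers) | CC(C)=CC[C@]1(C(O)C=C)[C@@H]2CC(C)=C[C@@]1(C(O)C=C)c1c(OC)ccc(OC)c12 | intermediate
23 | tetracyclic diol: ring A as cyclohex-2-ene-1,4-diol fused across C1–C8 (carbinol epimers), dimethyl ether | CC(C)=CC[C@@]12C(O)C=CC(O)[C@@]13C=C(C)C[C@@H]2c1c(OC)ccc(OC)c13 | intermediate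
24 | O,O′-dimethyl ether of the target (ring A ene-dione), ring configuration as in the target | CC(C)=CC[C@@]12C(=O)C=CC(=O)[C@@]13C=C(C)C[C@@H]2c1c(OC)ccc(OC)c13 | intermediate
25 | p-quinone of the target (arene ring oxidised), ring configuration as in the target | CC(C)=CC[C@@]12C(=O)C=CC(=O)[C@@]13C=C(C)C[C@@H]2C1=C3C(=O)C=CC1=O | intermediate
26 | CNP0513322.1: hydroquinone-fused bicyclo[3.2.1]octene with ring A ene-dione across C1–C8, 8-prenyl, 3-methyl; (1R,5R,8S) | CC(C)=CC[C@@]12C(=O)C=CC(=O)[C@@]13C=C(C)C[C@@H]2c1c(O)ccc(O)c13 | target

**Summary**

Total step count: 16. Longest linear sequence: 15 steps (from 3 through steps 2–16); 13 steps from 1.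

Steps most likely to fail:

Step 9 (Proposed new method). The cycloaddition may not occur at temperatures the Z-enoate tolerates, may divert into an intramolecular ene reaction or a stepwise diradical path that loses the C8 configuration, or may show little facial bias from the auxiliary. The fallback uses the known excited-state chemistry of 1-(2-vinylphenyl)buta-1,3-dienes. It sets out from 16 and comes back at 17. 16 is irradiated (about 350 nm, degassed dilute benzene), so that the same two bonds form stepwise, C1–C8 first to a benzylic/allylic biradical and then C4–C5 by 1,6-closure. Because the enoate photo-isomerises, control of C8 by alkene geometry is given up, and 17 has to be separated from its C8 epimer F1 and from the menthyl diastereomers.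

Step 14. The ruthenium carbene may engage the geminal prenyl group (five-membered ring closure with loss of isobutene) or may fail to close between the two hindered carbinols. The fallback closes ring A by enolate coupling instead of metathesis. It sets out from 19 and comes back at 24. Methylmagnesium bromide (excess, THF, −78 °C to rt) adds to both aldehydes to give the bis(1-hydroxyethyl) compound F2, and Dess–Martin oxidation gives the 1,8-diacetyl compound F3. Its bis(lithium enolate) (LiN(SiMe3)2, THF, −78 °C) is coupled oxidatively with CuCl2 to the saturated ring A 1,4-diketone F4. Dehydrogenation with 2-iodoxybenzoic acid (DMSO, 70 °C) then gives 24.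

Step 6. Oxidative addition at the doubly ortho-substituted bromide may be slow, and the arylpalladium species may instead cyclise onto the prenyl alkene (Heck path) or isomerise the Z-enoate. The fallback changes the order of arm construction. It sets out from 2 and comes back at 12. The aldehyde is protected as the dioxolane F5 (ethylene glycol, TsOH, PhMe, reflux with water removal). The same coupling with 11 on this simpler bromide gives the arylacetate acetal F6, and aqueous HCl in THF releases the aldehyde F7. The Z-selective olefination with 9 (NaH, THF, −78 °C, the phosphonate being the more acidic partner) then gives 12.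

**Further compounds**

F1 | step 9 | C8 epimer of 17 (prenyl syn to the benzo ring, menthyl ester over the C2=C3 bridge) | CC(C)=CC[C@@]1(C(=O)OC3CC(C)CCC3C(C)C)[C@@H]2CC(C)=C[C@@]1(C(=O)OCC)c1c(OC)ccc(OC)c12
F2 | step 14 | 1,8-bis(1-hydroxyethyl) analogue of 19 (carbinol epimers) | CC(C)=CC[C@]1(C(C)O)[C@@H]2CC(C)=C[C@@]1(C(C)O)c1c(OC)ccc(OC)c12
F3 | step 14 | 1,8-diacetyl analogue of 19 | CC(C)=CC[C@]1(C(C)=O)[C@@H]2CC(C)=C[C@@]1(C(C)=O)c1c(OC)ccc(OC)c12
F4 | step 14 | dihydro derivative of 24 (ring A as cyclohexane-1,4-dione) | CC(C)=CC[C@@]12C(=O)CCC(=O)[C@@]13C=C(C)C[C@@H]2c1c(OC)ccc(OC)c13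
F5 | step 6 | 2-(2-bromo-3,6-dimethoxyphenyl)-1,3-dioxolane | COc1ccc(OC)c(C2OCCO2)c1Br
F6 | step 6 | ethyl 2-[2-(1,3-dioxolan-2-yl)-3,6-dimethoxyphenyl]acetate | CCOC(=O)Cc1c(OC)ccc(OC)c1C1OCCO1
F7 | step 6 | ethyl 2-(2-formyl-3,6-dimethoxyphenyl)acetate | CCOC(=O)Cc1c(OC)ccc(OC)c1C=O
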